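Two questions stand on this flask, both apparent orders at a fixed conversion.

substrate 0.050 M; partner 1.80 equiv; free catalyst 0.59 mol%

    catalyst intermediate C → free catalyst + product (k1 = 11000 h⁻¹)
    substrate + free catalyst → catalyst intermediate A (k2 = 1500 M⁻¹ h⁻¹)
    2 partner → homo dimer (k3 = 33 M⁻¹ h⁻¹)
    catalyst intermediate B ⇌ released group + catalyst intermediate C (K4 = 0.23 M, k4 = 71 h⁻¹)
    partner + catalyst intermediate A → catalyst intermediate B (k5 = 1000 M⁻¹ h⁻¹)

* apparent order in free catalyst when 5.0% of the substrate are converted (percent change of the rate of making product for one percent more free catalyst charged)
* apparent order in partner when 5.0% of the substrate are converted (percent change of the rate of making product for one percent more partner charged)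

My reckoning freezes what hardly moves. By the point asked the substrate has lost 5.0%, so I hold [substrate] at its charge of 0.050 M. With 2.95 × 10⁻⁴ M of catalyst and 0.0900 M of partner, one round (free catalyst waiting for substrate, catalyst intermediate A for partner, catalyst intermediate B for release, catalyst intermediate C for collapse) takes 0.0386 h, so the cycle starts at 0.00764 M h⁻¹.

[partner] does not hold still: at the charge, dimerisation takes it at 0.535 M h⁻¹, far faster than the cycle does, so in my reckoning dimerisation sets it. Then the inverse of [partner] climbs steadily with time, and if I let the rate follow [partner], as a rough simplification, it falls by a factor of 2.72 for each 0.00447 M of product. The reach number is 0.559, the product at the point asked, taken as the substrate converted, divided by that reach of the catalyst.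

On this simplification the rate at that point is the starting rate times exp(−Q), and at a fixed charge of partner the time to it goes as exp(Q) minus one. More catalyst lowers Q, so the order in free catalyst is one plus Q, 1.56. One number is not enough for partner, since its charge does not enter Q. For that order I take a second number, the share of the starting round spent waiting for partner, 0.288.

The forecast gives 1.55 and 0.29, holding that “extra partner charge is largely lost to dimerisation”.

The simulation gives 1.6 and 0.30.

In this flask at 0.138 h, dimerisation uses partner 26 times as fast as capture by catalyst intermediate A does, while at 20.0 h that ratio is 0.0029. By then partner stands at 0.0145% of its charge and substrate at 80.2%. In the second flask, with twice the free catalyst, Q becomes 0.280, so the reckoned factor on the time to that conversion is 0.431, and that flask gives 0.414.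

The constants are made up; no experiment stands behind them.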